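**Plan**
1. Labels: A and A′ are the two 2,6-dimethoxyphenyl rings. Ring B carries the CH2 (C1 aroyl, C2 OH, C3 H, C4 Me, C5 OMe, C6 CH2). Ring C carries the CH2C(=O) ketone (C1′ ketone, C2′ OMe, C3′ Me, C4′ H, C5′ OH, C6′ aroyl).
2. Cuts, in order: C6′–C(=O)A′, then the benzylic CH2–C(=O) bond between rings B and C, then C1–C(=O)A. No ring is built, since all four arenes are bought.
3. Enabling feature: C5′–OH and C2′–OMe are para on ring C, so ring C can be oxidised to its 4,4-dimethoxycyclohexa-2,5-dienone. There C6′–H is the free end of the ene-dione C5′(=O)–C6′H=C1′–C(=O)CH2, and loss of one ketal methoxy group re-aromatises to exactly the OH/OMe pattern of the target.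
4. Two carbons of like (electrophilic) polarity are therefore joined by a decarboxylative aroyl-radical addition to the dearomatised ring. This is the last C–C bond and sits at the most crowded position of the molecule.
5. Forward: symmetric 4-methoxy-3,5-dimethylphenol → MOM ether → ortho-lithiation/aroylation (A–B ketone) → lateral lithiation of the methyl group ortho to that ketone plus a ring-C Weinreb amide (B–C link) → Br to OH → dearomatisation → radical acylation/re-aromatisation → MOM removal.
6. Stereochemistry: the target has no stereocentre, and the two centres formed in the key step are transient.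

Key step: step 10

Remark: the SMILES holds no stereocentre and no defined axis, so the compound is treated as achiral and the request for a single enantiomer needs no action.

**Step 1**
Reactants: 1 (4-methoxy-3,5-dimethylphenyl)boronic acid
Product: 2 4-methoxy-3,5-dimethylphenol
Conditions: 30% aq H2O2, THF, 0 °C → rt
Reagents that add atoms: hydrogen peroxide, OO
Why: Oxidative ipso-hydroxylation of an arylboronic acid (peroxide adds to boron, 1,2-aryl shift, hydrolysis) should give the mirror-symmetric phenol, and the aryl methyl ether and methyl groups are inert to neutral H2O2.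

**Step 2**
Reactants: 2 4-methoxy-3,5-dimethylphenol
Product: 3 2-methoxy-5-(methoxymethoxy)-1,3-dimethylbenzene
Conditions: MOMCl, i-Pr2NEt, CH2Cl2, 0 °C → rt
Reagents that add atoms: chloromethyl methyl ether (MOMCl), COCCl
Why: Standard MOM protection (O-alkylation of the phenol with an α-chloro ether) installs the acetal that later directs the lithiation, masks the acidic OH towards lithium bases and keeps ring B out of the hypervalent-iodine oxidation.

**Step 3**
Reactants: 3 2-methoxy-5-(methoxymethoxy)-1,3-dimethylbenzene; 4 2,6-dimethoxybenzoyl chloride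
Product: 6 (2,6-dimethoxyphenyl)[3-methoxy-6-(methoxymethoxy)-2,4-dimethylphenyl]methanone, via [3-methoxy-6-(methoxymethoxy)-2,4-dimethylphenyl]lithium 5 (not isolated)
Conditions: n-BuLi, TMEDA, THF, 0 °C; then cannulated into 4, THF, −78 °C → rt
Reagents that add atoms: n-butyllithium, [Li]CCCC (lithium of 5 only; no atom of it remains in 6)
Why: Directed ortho-metalation next to OMOM followed by acylation with an acid chloride: the two positions ortho to OMOM are equivalent by symmetry, so only one aryllithium can form, and the tetra-ortho-substituted ketone 6 is too hindered to take up a second aryllithium.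

**Step 4**
Reactants: 7 5-bromo-2-hydroxy-3-methylbenzoic acid
Product: 8 methyl 5-bromo-2-methoxy-3-methylbenzoate
Conditions: MeI (2.5 equiv), K2CO3, DMF, rt
Reagents that add atoms: iodomethane, CI
Why: Double SN2 O-methylation (carboxylate and phenolate) with MeI/K2CO3 is routine for salicylic acids and leaves the aryl bromide untouched.

**Step 5**
Reactants: 8 methyl 5-bromo-2-methoxy-3-methylbenzoate
Product: 9 5-bromo-N,2-dimethoxy-N,3-dimethylbenzamide
Conditions: MeNH(OMe)·HCl, i-PrMgCl, THF, −20 → 0 °C
Reagents that add atoms: N,O-dimethylhydroxylamine hydrochloride, CNOC.Cl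
Why: Weinreb amide synthesis by aminolysis of the ester with the chloromagnesium amide made in situ; an electron-neutral aryl bromide does not undergo Br/Mg exchange with i-PrMgCl at this temperature in the absence of LiCl.

**Step 6**
Reactants: 6 (2,6-dimethoxyphenyl)[3-methoxy-6-(methoxymethoxy)-2,4-dimethylphenyl]methanone; 9 5-bromo-N,2-dimethoxy-N,3-dimethylbenzamide
Product: 11 1-(5-bromo-2-methoxy-3-methylphenyl)-2-[2-(2,6-dimethoxybenzoyl)-6-methoxy-3-(methoxymethoxy)-5-methylphenyl]ethan-1-one, via {[2-(2,6-dimethoxybenzoyl)-6-methoxy-3-(methoxymethoxy)-5-methylphenyl]methyl}lithium (o-quinodimethane enolate) 10 (not isolated)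
Conditions: TMPH, n-BuLi, THF, 0 °C (LiTMP); 6, −78 °C; then 9, −78 → −20 °C; H2O
Reagents that add atoms: n-butyllithium, [Li]CCCC (lithium of 10 only, passed on through LiTMP)
Why: Lateral lithiation followed by Weinreb ketone synthesis: the C6 methyl group is ortho to the non-enolisable, sterically shielded ketone, so the non-nucleophilic amide base, guided by the carbonyl and C5-OMe oxygens, should remove its vinylogously acidic proton to give 10, which attacks 9 through the benzylic carbon, and the stable tetrahedral chelate prevents both over-addition and proton exchange with the more acidic product.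

**Step 7**
Reactants: 11 1-(5-bromo-2-methoxy-3-methylphenyl)-2-[2-(2,6-dimethoxybenzoyl)-6-methoxy-3-(methoxymethoxy)-5-methylphenyl]ethan-1-one
Product: 13 2-[2-(2,6-dimethoxybenzoyl)-6-methoxy-3-(methoxymethoxy)-5-methylphenyl]-1-(5-hydroxy-2-methoxy-3-methylphenyl)ethan-1-one, via the C5′ pinacol boronate of 11 12 (not isolated)
Conditions: B2pin2, Pd(dppf)Cl2 (5 mol %), KOAc, 1,4-dioxane, 90 °C; then NaBO3·4H2O, THF–H2O, rt
Reagents that add atoms: bis(pinacolato)diboron, CC1(C)OB(OC1(C)C)B1OC(C)(C)C(C)(C)O1 (boryl group of 12); sodium perborate (used as the tetrahydrate), [Na+].[Na+].O[B-]1(O)OO[B-](O)(O)OO1 (phenol oxygen of 13)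
Why: Miyaura borylation of the aryl bromide and in-flask oxidation of the boronate (ipso-hydroxylation) unmask the C5′ phenol under weakly basic conditions that tolerate both ketones, the acidic CH2 and the MOM acetal.

**Step 8**
Reactants: 13 2-[2-(2,6-dimethoxybenzoyl)-6-methoxy-3-(methoxymethoxy)-5-methylphenyl]-1-(5-hydroxy-2-methoxy-3-methylphenyl)ethan-1-one
Product: 14 3-{[2-(2,6-dimethoxybenzoyl)-6-methoxy-3-(methoxymethoxy)-5-methylphenyl]acetyl}-4,4-dimethoxy-5-methylcyclohexa-2,5-dien-1-one
Conditions: PhI(OAc)2 (1.05 equiv), MeOH, 0 °C, short time; NaHCO3 work-up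
Reagents that add atoms: methanol, CO
Why: Hypervalent-iodine oxidative dearomatisation of a 4-methoxyphenol in methanol gives the p-quinone monoketal because the phenoxenium ion is trapped at the methoxy-bearing para carbon C2′; ring B has no free OH and is not attacked, and the short reaction at 0 °C limits addition of methanol to the new ene-dione.

**Step 9**
Reactants: 15 1-(2,6-dimethoxyphenyl)ethan-1-one
Product: 16 2-(2,6-dimethoxyphenyl)-2-oxoacetic acid
Conditions: SeO2, pyridine, 110 °C
Reagents that add atoms: selenium dioxide, O=[Se]=O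
Why: Riley oxidation of an aryl methyl ketone with SeO2 in pyridine runs through the glyoxal to the arylglyoxylic acid and is the standard entry to α-keto acids used as acyl-radical precursors.

**Step 10**
Reactants: 14 3-{[2-(2,6-dimethoxybenzoyl)-6-methoxy-3-(methoxymethoxy)-5-methylphenyl]acetyl}-4,4-dimethoxy-5-methylcyclohexa-2,5-dien-1-one; 16 2-(2,6-dimethoxyphenyl)-2-oxoacetic acid
Product: 18 1-[2-(2,6-dimethoxybenzoyl)-3-hydroxy-6-methoxy-5-methylphenyl]-2-[2-(2,6-dimethoxybenzoyl)-6-methoxy-3-(methoxymethoxy)-5-methylphenyl]ethan-1-one, via 6-(2,6-dimethoxybenzoyl)-5-{[2-(2,6-dimethoxybenzoyl)-6-methoxy-3-(methoxymethoxy)-5-methylphenyl]acetyl}-4,4-dimethoxy-3-methylcyclohex-2-en-1-one 17 (not isolated)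
Conditions: 16 (1.5 equiv), 2,4,6-collidine (1.5 equiv), Ru(bpz)3(PF6)2 (2 mol %), degassed MeCN, 450 nm LED, rt; SiO2
Reagents that add atoms: none
Why: Proposed new method: blue-light-excited Ru(bpz)3(2+) oxidises the collidinium carboxylate of 16, CO2 is lost, and the nucleophilic σ-type 2,6-dimethoxybenzoyl radical adds to C6′–H of 14, the only unsubstituted end of the ene-dione C5′(=O)–C6′H=C1′–C(=O)CH2, to leave a tertiary α-keto radical at C1′. Ru(I) reduces that radical to the enolate (protonated form: 17), which expels one methoxide of the adjacent C2′ ketal (E1cB), and enolisation of the C6′–H β-diketone then restores ring C as the chelated phenol 18, so the overall change 14 + 16 → 18 + CO2 + MeOH is redox-neutral and driven by aromatisation. The closest known reaction types are the photoredox decarboxylative Giese acylation of Michael acceptors with α-keto acids, the photochemical acylation of 1,4-quinones with aldehydes, and the conjugate addition/aromatisation of quinone monoketals with two-electron carbon nucleophiles; what is new is an acyl radical on an acyl-activated quinone monoketal. No ring is closed, and the two stereocentres of 17 (C1′, C6′) need no control because both become sp2 again. The step needs site selectivity among the four olefinic carbons of the dienone: C1′ and C3′ are fully substituted, attack at C4′ would give a radical without carbonyl stabilisation, and only attack at C6′ gives the ketone-stabilised radical; the OH/OMe pattern is secured because O5′ is the dienone carbonyl and O2′ keeps one methyl group, and an early radical transition state on a flat sp2 CH avoids the steric penalty of an ionic acylation at this doubly flanked position. A photocatalyst whose reduced form is only weakly reducing limits electron transfer to 14 itself, 450 nm light is not absorbed by the o-alkylbenzophenone or the dienone, and collidine (blocked at 2, 4 and 6 against radical attack) buffers 16 without deprotonating the acidic CH2 or opening the ketal and MOM acetals.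

**Step 11**
Reactants: 18 1-[2-(2,6-dimethoxybenzoyl)-3-hydroxy-6-methoxy-5-methylphenyl]-2-[2-(2,6-dimethoxybenzoyl)-6-methoxy-3-(methoxymethoxy)-5-methylphenyl]ethan-1-one
Product: 19 acredinone B, 1,2-bis[2-(2,6-dimethoxybenzoyl)-3-hydroxy-6-methoxy-5-methylphenyl]ethan-1-one
Conditions: 2 M aq HCl, THF, 45 °C
Reagents that add atoms: none
Why: Acid-catalysed hydrolysis of the MOM acetal, accelerated by the neighbouring carbonyl group, frees the C2 phenol while the aryl methyl ethers and hindered ketones stay intact, and any reversible hemiketal or benzopyrylium formation of the 1,5-diketone is undone on aqueous work-up.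

**Compound list**
1 | (4-methoxy-3,5-dimethylphenyl)boronic acid | COc1c(C)cc(cc1C)B(O)O | starting material
2 | 4-methoxy-3,5-dimethylphenol | COc1c(C)cc(O)cc1C | intermediate
3 | 2-methoxy-5-(methoxymethoxy)-1,3-dimethylbenzene | COCOc1cc(C)c(OC)c(C)c1 | intermediate
4 | 2,6-dimethoxybenzoyl chloride | COc1cccc(OC)c1C(=O)Cl | starting material
5 | [3-methoxy-6-(methoxymethoxy)-2,4-dimethylphenyl]lithium | [Li]c1c(C)c(OC)c(C)cc1OCOC | intermediate (not isolated)
6 | (2,6-dimethoxyphenyl)[3-methoxy-6-(methoxymethoxy)-2,4-dimethylphenyl]methanone | COCOc1cc(C)c(OC)c(C)c1C(=O)c1c(OC)cccc1OC | intermediate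
7 | 5-bromo-2-hydroxy-3-methylbenzoic acid | Cc1cc(Br)cc(C(=O)O)c1O | starting material
8 | methyl 5-bromo-2-methoxy-3-methylbenzoate | COC(=O)c1cc(Br)cc(C)c1OC | intermediate
9 | 5-bromo-N,2-dimethoxy-N,3-dimethylbenzamide | CON(C)C(=O)c1cc(Br)cc(C)c1OC | intermediate
10 | {[2-(2,6-dimethoxybenzoyl)-6-methoxy-3-(methoxymethoxy)-5-methylphenyl]methyl}lithium (drawn as the benzylic lithium form of the o-quinodimethane enolate) | [Li]Cc1c(OC)c(C)cc(OCOC)c1C(=O)c1c(OC)cccc1OC | intermediate (not isolated)
11 | 1-(5-bromo-2-methoxy-3-methylphenyl)-2-[2-(2,6-dimethoxybenzoyl)-6-methoxy-3-(methoxymethoxy)-5-methylphenyl]ethan-1-one | COCOc1cc(C)c(OC)c(CC(=O)c2cc(Br)cc(C)c2OC)c1C(=O)c1c(OC)cccc1OC | intermediate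
12 | C5′ pinacol boronate of 11 (Bpin in place of Br) | COCOc1cc(C)c(OC)c(CC(=O)c2cc(B3OC(C)(C)C(C)(C)O3)cc(C)c2OC)c1C(=O)c1c(OC)cccc1OC | intermediate (not isolated)
13 | 2-[2-(2,6-dimethoxybenzoyl)-6-methoxy-3-(methoxymethoxy)-5-methylphenyl]-1-(5-hydroxy-2-methoxy-3-methylphenyl)ethan-1-one | COCOc1cc(C)c(OC)c(CC(=O)c2cc(O)cc(C)c2OC)c1C(=O)c1c(OC)cccc1OC | intermediate
14 | 3-{[2-(2,6-dimethoxybenzoyl)-6-methoxy-3-(methoxymethoxy)-5-methylphenyl]acetyl}-4,4-dimethoxy-5-methylcyclohexa-2,5-dien-1-one | COCOc1cc(C)c(OC)c(CC(=O)C2=CC(=O)C=C(C)C2(OC)OC)c1C(=O)c1c(OC)cccc1OC | intermediate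
15 | 1-(2,6-dimethoxyphenyl)ethan-1-one | CC(=O)c1c(OC)cccc1OC | starting material
16 | 2-(2,6-dimethoxyphenyl)-2-oxoacetic acid | COc1cccc(OC)c1C(=O)C(=O)O | intermediate
17 | 6-(2,6-dimethoxybenzoyl)-5-{[2-(2,6-dimethoxybenzoyl)-6-methoxy-3-(methoxymethoxy)-5-methylphenyl]acetyl}-4,4-dimethoxy-3-methylcyclohex-2-en-1-one (racemic, diastereomer mixture; both centres are lost on aromatisation, so no descriptors are given) | COCOc1cc(C)c(OC)c(CC(=O)C2C(C(=O)c3c(OC)cccc3OC)C(=O)C=C(C)C2(OC)OC)c1C(=O)c1c(OC)cccc1OC | intermediate (not isolated)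
18 | 1-[2-(2,6-dimethoxybenzoyl)-3-hydroxy-6-methoxy-5-methylphenyl]-2-[2-(2,6-dimethoxybenzoyl)-6-methoxy-3-(methoxymethoxy)-5-methylphenyl]ethan-1-one | COCOc1cc(C)c(OC)c(CC(=O)c2c(OC)c(C)cc(O)c2C(=O)c2c(OC)cccc2OC)c1C(=O)c1c(OC)cccc1OC | intermediate
19 | acredinone B, 1,2-bis[2-(2,6-dimethoxybenzoyl)-3-hydroxy-6-methoxy-5-methylphenyl]ethan-1-one (achiral) | COc1cccc(OC)c1C(=O)c1c(O)cc(C)c(OC)c1CC(=O)c1c(OC)c(C)cc(O)c1C(=O)c1c(OC)cccc1OC | target

**Totals**
Total step count: 11.
Longest linear sequence: 8 steps (1, 2, 3, 6, 7, 8, 10, 11).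

**Steps most likely to fail**

Step 10.
- What may go wrong: electron transfer from the reduced photocatalyst to the ene-dione with loss of methoxide (re-aromatisation without C–C bond formation), slow capture of the hindered aroyl radical, or acid-induced loss of the ketal.
- Fallback: known chemistry with no late acylation, in which both benzophenones come from the symmetric aroylation of step 3. It sets out from 6 and comes back at 19.
- The lateral anion 10, made from 6 as in step 6, is hydroxylated with a Davis oxaziridine to [2-(hydroxymethyl)-3-methoxy-6-(methoxymethoxy)-4-methylphenyl](2,6-dimethoxyphenyl)methanone F1.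
- Dess–Martin oxidation gives 2-(2,6-dimethoxybenzoyl)-6-methoxy-3-(methoxymethoxy)-5-methylbenzaldehyde F2.
- A second portion of 10 adds to the aldehyde (the hindered ketones are spared) to give racemic 1,2-bis[2-(2,6-dimethoxybenzoyl)-6-methoxy-3-(methoxymethoxy)-5-methylphenyl]ethan-1-ol F3.
- Dess–Martin oxidation gives 1,2-bis[2-(2,6-dimethoxybenzoyl)-6-methoxy-3-(methoxymethoxy)-5-methylphenyl]ethan-1-one F4.
- Aqueous HCl as in step 11 removes both acetals to give 19.

Step 6.
- What may go wrong: competing deprotonation of the C4 methyl group (para to the ketone) or of ring positions, poor planarisation of the twisted ketone in the dienolate, or electron or hydride transfer to the ketone.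
- Fallback: an o-toluate lateral lithiation with an isocoumarin as a temporary ring, so that the A–B ketone is made last. It sets out from 3 and comes back at 11.
- Compound 3 is lithiated as in step 3 (5) and quenched with methyl chloroformate to methyl 3-methoxy-6-(methoxymethoxy)-2,4-dimethylbenzoate F5.
- LDA at −78 °C removes a proton of the methyl group ortho to the ester to give {[6-methoxy-2-(methoxycarbonyl)-3-(methoxymethoxy)-5-methylphenyl]methyl}lithium F6.
- F6 adds to 9 to give methyl 2-[2-(5-bromo-2-methoxy-3-methylphenyl)-2-oxoethyl]-3-methoxy-6-(methoxymethoxy)-4-methylbenzoate F7.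
- DBU in warm toluene closes the enol oxygen onto the ester to give 3-(5-bromo-2-methoxy-3-methylphenyl)-5-methoxy-8-(methoxymethoxy)-6-methyl-1H-isochromen-1-one F8.
- 1,3-Dimethoxybenzene and n-BuLi give (2,6-dimethoxyphenyl)lithium F9. It adds to the lactone carbonyl, the ring opens to the ketone enolate (which blocks a second addition), and protonation gives 11.

Step 3.
- What may go wrong: incomplete ring metalation or competing lateral metalation of 3, and sluggish intermolecular acylation between two di-ortho-substituted partners.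
- Fallback: the acyl group is delivered intramolecularly from oxygen. It sets out from 2 and comes back at 6.
- NBS brominates one of the two equivalent ortho positions of 2 to give 2-bromo-4-methoxy-3,5-dimethylphenol F10.
- Acylation with 4 (Et3N, DMAP) gives 2-bromo-4-methoxy-3,5-dimethylphenyl 2,6-dimethoxybenzoate F11.
- n-BuLi at −78 °C triggers a bromine–lithium-exchange-induced anionic Fries rearrangement (1,3 O→C acyl shift) to (2,6-dimethoxyphenyl)(6-hydroxy-3-methoxy-2,4-dimethylphenyl)methanone F12.
- MOMCl/i-Pr2NEt gives 6.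

**Further compounds**
F1 | step 10 | [2-(hydroxymethyl)-3-methoxy-6-(methoxymethoxy)-4-methylphenyl](2,6-dimethoxyphenyl)methanone | COCOc1cc(C)c(OC)c(CO)c1C(=O)c1c(OC)cccc1OC
F2 | step 10 | 2-(2,6-dimethoxybenzoyl)-6-methoxy-3-(methoxymethoxy)-5-methylbenzaldehyde | COCOc1cc(C)c(OC)c(C=O)c1C(=O)c1c(OC)cccc1OC
F3 | step 10 | 1,2-bis[2-(2,6-dimethoxybenzoyl)-6-methoxy-3-(methoxymethoxy)-5-methylphenyl]ethan-1-ol (racemic) | COCOc1cc(C)c(OC)c(CC(O)c2c(OC)c(C)cc(OCOC)c2C(=O)c2c(OC)cccc2OC)c1C(=O)c1c(OC)cccc1OC
F4 | step 10 | 1,2-bis[2-(2,6-dimethoxybenzoyl)-6-methoxy-3-(methoxymethoxy)-5-methylphenyl]ethan-1-one | COCOc1cc(C)c(OC)c(CC(=O)c2c(OC)c(C)cc(OCOC)c2C(=O)c2c(OC)cccc2OC)c1C(=O)c1c(OC)cccc1OC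
F5 | step 6 | methyl 3-methoxy-6-(methoxymethoxy)-2,4-dimethylbenzoate | COCOc1cc(C)c(OC)c(C)c1C(=O)OC
F6 | step 6 | {[6-methoxy-2-(methoxycarbonyl)-3-(methoxymethoxy)-5-methylphenyl]methyl}lithium | [Li]Cc1c(OC)c(C)cc(OCOC)c1C(=O)OC
F7 | step 6 | methyl 2-[2-(5-bromo-2-methoxy-3-methylphenyl)-2-oxoethyl]-3-methoxy-6-(methoxymethoxy)-4-methylbenzoate | COCOc1cc(C)c(OC)c(CC(=O)c2cc(Br)cc(C)c2OC)c1C(=O)OC
F8 | step 6 | 3-(5-bromo-2-methoxy-3-methylphenyl)-5-methoxy-8-(methoxymethoxy)-6-methyl-1H-isochromen-1-one | COCOc1cc(C)c(OC)c2C=C(c3cc(Br)cc(C)c3OC)OC(=O)c12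
F9 | step 6 | (2,6-dimethoxyphenyl)lithium | [Li]c1c(OC)cccc1OC
F10 | step 3 | 2-bromo-4-methoxy-3,5-dimethylphenol | COc1c(C)cc(O)c(Br)c1C
F11 | step 3 | 2-bromo-4-methoxy-3,5-dimethylphenyl 2,6-dimethoxybenzoate | COc1cccc(OC)c1C(=O)Oc1cc(C)c(OC)c(C)c1Br
F12 | step 3 | (2,6-dimethoxyphenyl)(6-hydroxy-3-methoxy-2,4-dimethylphenyl)methanone | COc1cccc(OC)c1C(=O)c1c(O)cc(C)c(OC)c1C
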